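The readings were computed for an exercise, noise included.

The amounts I started from were the J readings of three runs, of which ochre and violet differ in G while holding L as in the flask asked about.

in all of them: Q 0.40 M (fed, over 10 h)

| run | L | G | remark | time | volume of the second phase over the first |
|---|---|---|---|---|---|
| ochre | 0.72 M | 0.27 M | run made earlier |  |  |
| violet | 0.72 M | 0.60 M | run made earlier |  |  |
| grey | 1.1 M | 0.40 M | run made earlier |  |  |
| flask | 0.720 M | 0.400 M |  | 15 d | 1.0 |

| run | time / d | J / % |
|---|---|---|
| ochre | 0.125 | 3.7 |
| ochre | 0.333 | 17.2 |
| ochre | 0.833 | 13.5 |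
| ochre | 2.08 | 1.3 |
| ochre | 5.00 | 0 |
| ochre | 12.0 | 0.4 |
| violet | 0.125 | 3.3 |
| violet | 0.333 | 13.8 |
| violet | 0.833 | 9.0 |
| violet | 2.08 | 0 |
| violet | 5.00 | 0 |
| violet | 12.0 | 0.3 |
| grey | 0.125 | 4.4 |
| grey | 0.417 | 15.8 |
| grey | 1.25 | 0.8 |
| grey | 4.00 | 0.8 |
| grey | 12.0 | 0.6 |

(standard deviation of a reading: 1 percentage point)

- when, up to 15 d, the flask holds most J
- the amount of J, in percent of the Q charged, at that time

- in the second phase: L; everything else is in the first
- charges count per volume of the first phase; a concentration in a rate is the amount of a species over the volume of its own phase; every rate counts per litre of the first phase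
- what was read earlier has a scatter of 1 percentage point, one standard deviation
- the earlier runs hold the two phases in the same ratio of volumes as the flask asked about
- a reading or a percentage of J counts all its forms, free or not
- percentages count the whole charge, also what has not yet gone in

At 0.333 d the ochre run read 17.2% and the violet run 13.8%, so I supposed a side path for Q and took its rate over the rate of the path to J, a quotient in which time drops out, as proportional to G at this L. Those two readings gave 0.935 L mol⁻¹, which put the flask at 0.374: this loss number, a selectivity factor, counts the Q leaving by the side path for each Q going the way of J. From it I reckoned J in the flask at that same time as 15.7%. One number was not enough, though: it required violet to stand at 0.802 of ochre throughout, yet at 0.833 d the readings gave a lower 0.667, and at 2.08 d they stood at 1.3% and 0%, so J was itself lost once formed.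

The forecast gave 19% at 0.43 d, holding that J “peaks about when the feed ends”; its figure stood for the peak, whereas mine stood for the earlier 0.333 d.

The flask gave 19.0% at 0.471 d.

    Z + J → X (k = 5.10 × 10⁻⁴ L mol⁻¹ s⁻¹)
    Z ⇌ L, rate k2*([Z] - [L]/K2) per volume of the first phase (partition coefficient = 0.590, kL = 1.50 × 10⁻⁵ s⁻¹)
    E ⇌ J, rate k3*(cs3 - [J]) while solid is left; crystals form when [J] > cs3 (solubility = 0.350 M, k = 0.00140 s⁻¹)
    Q + Z → J (k = 3.00 × 10⁻⁴ L mol⁻¹ s⁻¹)
    Q + G → D (k = 4.80 × 10⁻⁵ L mol⁻¹ s⁻¹)

At that time the flask held D at 19.8% against 47.9% in J and X together, a quotient of 0.413 beside my 0.374. For the same flask with 1.0 M of G, the number became 0.935, so I expected 48.3% of the Q to end as D. The computed flask ended with D at 48.9%, and its highest J was 14.6%, which is 4.4 percentage points lower than the forecast's figure, so that figure would not have held for that much G.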